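**Plan**

- Retrosynthesis: the O6 ester and the silyl groups are removed first. Ring B is then opened at C6–C7 (the C11–C13 acrylate arrives with C7 as an ester-bearing allylsilane), C4=C15 is cut, and last C5–C6 and C9–C10 are cut together on ring A.
- Enabling feature: on ring A the C3 oxygen and the C5–C6 bond are 1,3-cis, and C10 (bearing C14) is the α-carbon and C5 the β-carbon of a C1 carbonyl. A CH2 radical held through silicon on O3 of a 2-methylcyclohexenone can therefore bond to C5 and leave a C10 radical that takes up C9.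
- Forward order: (R)-carvone → ring A enone with the O3 tether → key step (temporary siloxane ring; C5–C6 and C9–C10) → C1 reduction and oxidative removal of silicon → C15 at C4 → ring B closed last at C6–C7 → O6 acylation and desilylation.
- Stereochemistry: C3 comes from carvone (Criegee rearrangement, retention) and sets C5 (tether) and C10 (anti allylation). C1 is set by exo hydride, C3 is reset by axial hydride after it has served, and C6/C7 by a trans-diequatorial chair closure.

Key step: step 4

Remark: the target is read as (1R,3S,5S,6S,7S,10R), i.e. 1β,3β-diol, 6α-acyloxy, 5α-H, 7α-H, 10β-methyl. Eudesmane locants are used for every intermediate (in monocycles C6 is the one-carbon arm on C5, C9–C7 the chain on C10, C14 the C10 methyl; β is the face of C14).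
Remark: the C4 epimers of 18/19 and the E/Z isomers of 31–33 converge, so neither needs to be controlled.

**Route**

Step 1
Reactants: 1 (R)-carvone
Product: 4 (R)-5-acetoxy-2-methylcyclohex-2-en-1-one, via methoxy hydroperoxide 2 (not isolated), via peroxyacetate 3 (not isolated)
Conditions: O3 (to consumption of 1), CH2Cl2–MeOH, −78 °C; then Ac2O, Et3N, DMAP (cat.), −78 °C → rt
Reagents that add atoms: ozone, O=[O+][O-]; methanol, CO (oxygen only, through 2)
Why: Ozonolysis of the electron-rich isopropenyl alkene in methanol followed by Criegee rearrangement of the derived peroxyacetate moves the ring carbon from carbon to oxygen with retention, so the carvone centre becomes the future C3–O centre.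

Step 2
Reactants: 4 (R)-5-acetoxy-2-methylcyclohex-2-en-1-one
Product: 5 (R)-5-hydroxy-2-methylcyclohex-2-en-1-one
Conditions: K2CO3 (0.2 equiv), MeOH, −10 °C
Reagents that add atoms: none
Why: Base-catalysed transesterification (methanolysis) at low temperature frees the hydroxyl before E1cB loss of the β-oxygen can compete; no stereocentre is formed.

Step 3
Reactants: 5 (R)-5-hydroxy-2-methylcyclohex-2-en-1-one; 6 (bromomethyl)chlorodimethylsilane
Product: 7 (R)-5-{[(bromomethyl)dimethylsilyl]oxy}-2-methylcyclohex-2-en-1-one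
Conditions: Et3N, DMAP (cat.), CH2Cl2, 0 °C; used after filtration
Reagents that add atoms: none
Why: Amine-mediated O-silylation of the secondary alcohol installs the tether that carries the future C6; no stereocentre is formed.

Step 4
Reactants: 7 (R)-5-{[(bromomethyl)dimethylsilyl]oxy}-2-methylcyclohex-2-en-1-one; 8 allyltributylstannane
Product: 11 (1R,5S,6R)-6-allyl-3,3,6-trimethyl-2-oxa-3-silabicyclo[3.3.1]nonan-7-one, via silylmethyl radical 9 (not isolated), via C10 keto radical 10 (not isolated)
Conditions: 8 (3 equiv), AIBN (0.2 equiv, in portions), PhH (0.05 M), 80 °C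
Reagents that add atoms: none
Why: Proposed new method: tributyltin radical abstracts bromine from 7, the nucleophilic α-silyl radical 9 adds to C5 (the enone β-carbon), and the electrophilic tertiary α-keto radical 10 is then allylated by 8 in an SH2′ step that releases the chain-carrying tin radical. The closest known reactions are the (bromomethyl)silyl ether radical cyclisation (Nishiyama–Stork) and the Keck allylation of α-carbonyl radicals, here joined in one chain on a β-silyloxy enone. The only ring closed is the six-membered siloxane, formed 6-exo-trig from the conformer with the C3 oxygen axial, which bridges C3 and C5 as a 2-oxa-3-silabicyclo[3.3.1]nonane. C5 is set by the tether, which can reach the alkene only on the face of the C3 oxygen; C10 is set by approach of 8 anti to the new axial C5–C6 bond and the bridge, so that C9 ends trans and C14 cis to C6. The step needs ring closure to precede allyl transfer and bonding at C5 rather than C10, and both should follow from polarity and geometry: the silyl-substituted radical is matched to the electron-poor β-carbon (7-endo attack at C10 is mismatched and hindered by C14) and reacts only slowly with the electron-rich stannane, whereas the α-keto radical is matched to it.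

Step 5
Reactants: 11 (1R,5S,6R)-6-allyl-3,3,6-trimethyl-2-oxa-3-silabicyclo[3.3.1]nonan-7-one
Product: 12 (1R,5S,6R,7R)-6-allyl-3,3,6-trimethyl-2-oxa-3-silabicyclo[3.3.1]nonan-7-ol (1β-OH)
Conditions: L-Selectride, THF, −78 °C; AcOH quench at −78 °C, non-oxidative work-up
Reagents that add atoms: none
Why: Reduction with a bulky trialkylborohydride should occur from the exo (α) face, because O3 and C6 of the bridge are syn-axial to the C1 carbonyl on the β face, giving the 1β (endo) alcohol; the cold acid quench keeps the alkoxide from attacking silicon.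

Step 6
Reactants: 12 1β-alcohol
Product: 13 1β-tert-butyldimethylsilyl ether of 12
Conditions: TBSOTf, 2,6-lutidine, CH2Cl2, 0 °C → rt
Reagents that add atoms: tert-butyldimethylsilyl triflate, CC(C)(C)[Si](C)(C)OS(=O)(=O)C(F)(F)F
Why: Silyl triflate silylation of a hindered secondary alcohol protects O1 for the rest of the route; no stereocentre is formed.

Step 7
Reactants: 13 1β-TBS ether of the bridged siloxane
Product: 14 ring-A diol (1β-OTBS, 3β-OH, C6-OH, 10α-allyl)
Conditions: 30% H2O2, KHCO3, THF–MeOH (1:1), 50 °C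
Reagents that add atoms: hydrogen peroxide, OO
Why: Tamao oxidation of the alkoxysilane replaces the C6–Si bond by C6–OH and releases O3, so ring A relaxes to the chair with O1, O3 and C6 equatorial; no stereocentre is changed.

Step 8
Reactants: 14 ring-A diol
Product: 15 6-O-triethylsilyl ether of 14
Conditions: TESCl (1.05 equiv), imidazole, CH2Cl2, −78 → −40 °C
Reagents that add atoms: chlorotriethylsilane, CC[Si](Cl)(CC)CC
Why: Silylation with a trialkylsilyl chloride at low temperature discriminates the primary C6 hydroxyl from the secondary C3 hydroxyl on steric grounds.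

Step 9
Reactants: 15 6-O-TES ether
Product: 16 C3 ketone (1β-OTBS, 6-OTES, 10α-allyl)
Conditions: Dess–Martin periodinane, NaHCO3, CH2Cl2, rt
Reagents that add atoms: none
Why: Dess–Martin oxidation gives the ketone that activates C4; the carvone-derived C3 centre has done its work in step 4 and is deliberately erased here, to be reset in step 12.

Step 10
Reactants: 16 C3 ketone
Product: 18 4α-(dimethylaminomethyl) C3 ketone, via lithium enolate 17 (not isolated)
Conditions: LDA (1.1 equiv), THF, −78 °C; then CH2=NMe2+ I−, −78 °C → rt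
Reagents that add atoms: N,N-dimethylmethyleneiminium iodide (Eschenmoser's salt), C=[N+](C)C.[I-]
Why: Kinetic deprotonation should take place at C4, away from C2, which is flanked by the β-silyloxy carbon C1 (β-oxygen effect plus the bulk of the OTBS group), and the enolate is trapped in a Mannich reaction; the C4 configuration is inconsequential.

Step 11
Reactants: 18 4α-(dimethylaminomethyl) C3 ketone
Product: 20 4(15)-methylene C3 ketone, via ammonium iodide 19 (not isolated)
Conditions: MeI, CH2Cl2, rt; evaporate; sat. aq. NaHCO3/CH2Cl2, rt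
Reagents that add atoms: none
Why: N-Methylation and Hofmann-type (E1cB) loss of trimethylamine from the β-ammonio ketone gives the exocyclic enone without exposing the β-silyloxy ketone to strong base.

Step 12
Reactants: 20 4(15)-methylene C3 ketone
Product: 21 3β-allylic alcohol
Conditions: NaBH4, CeCl3·7H2O, MeOH, −78 °C
Reagents that add atoms: none
Why: Luche 1,2-reduction with axial hydride delivery on the α face, which carries only the axial hydrogens at C1 and C5, should give the equatorial 3β alcohol and so restore the original C3 configuration.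

Step 13
Reactants: 21 3β-allylic alcohol
Product: 22 1β,3β-bis-TBS ether (6-OTES, 4(15)-ene, 10α-allyl)
Conditions: TBSCl, imidazole, DMF, rt
Reagents that add atoms: tert-butyldimethylsilyl chloride, CC(C)(C)[Si](C)(C)Cl
Why: Imidazole-promoted silylation of the unhindered allylic hydroxyl; no stereocentre is formed.

Step 14
Reactants: 22 1β,3β-bis-TBS ether
Product: 24 C7 primary alcohol, via disiamylborane adduct 23 (not isolated)
Conditions: Sia2BH (from BH3·THF and 2-methylbut-2-ene), THF, 0 °C; then 3 M NaOH, 30% H2O2, 0 °C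
Reagents that add atoms: hydrogen peroxide, OO
Why: Hydroboration–oxidation with a hindered dialkylborane is anti-Markovnikov and selective for the monosubstituted allyl alkene over the 1,1-disubstituted, doubly α-branched C4(15) alkene.

Step 15
Reactants: 24 C7 primary alcohol
Product: 25 C7 aldehyde
Conditions: Dess–Martin periodinane, NaHCO3, CH2Cl2, 0 °C → rt
Reagents that add atoms: none
Why: Dess–Martin oxidation of a primary alcohol to an aldehyde that has no α-stereocentre.

Step 16
Reactants: 26 trimethyl phosphonoacetate; 27 (iodomethyl)trimethylsilane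
Product: 29 methyl 2-(dimethoxyphosphoryl)-3-(trimethylsilyl)propanoate, via sodium salt 28 (not isolated)
Conditions: NaH, DME, 0 °C → rt; then 27, 70 °C
Reagents that add atoms: none
Why: C-Alkylation of the sodium phosphonoacetate with the SN2-active α-silyl iodide gives the silylmethyl Horner–Wadsworth–Emmons reagent (racemic; its stereocentre is lost in step 17).

Step 17
Reactants: 25 C7 aldehyde; 29 methyl 2-(dimethoxyphosphoryl)-3-(trimethylsilyl)propanoate
Product: 31 methyl 2-(trimethylsilylmethyl)alk-2-enoate (C7=C11; E/Z), via sodium salt 30 (not isolated)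
Conditions: NaH, THF, 0 °C; then 25, 0 °C → rt
Reagents that add atoms: none
Why: Horner–Wadsworth–Emmons olefination of the unhindered aldehyde forms C7=C11 and brings in C11–C13 as an ester-bearing allylsilane; both alkene isomers are usable.

Step 18
Reactants: 31 allylsilane ester (6-OTES)
Product: 32 C6 primary alcohol
Conditions: PPTS (cat.), MeOH–CH2Cl2, 0 °C
Reagents that add atoms: none
Why: Acid-catalysed methanolysis removes the primary triethylsilyl ether selectively in the presence of the two secondary TBS ethers and the electron-poor allylsilane.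

Step 19
Reactants: 32 C6 primary alcohol
Product: 33 C6 aldehyde
Conditions: Dess–Martin periodinane, pyridine, CH2Cl2, 0 °C; used at once
Reagents that add atoms: none
Why: Buffered Dess–Martin oxidation forms the aldehyde under non-basic conditions, so that neither epimerisation at C5 nor migration of the C4(15) alkene into conjugation is provoked.

Step 20
Reactants: 33 C6 aldehyde
Product: 34 methyl 1β,3β-bis(tert-butyldimethylsilyloxy)-6α-hydroxyeudesma-4(15),11(13)-dien-12-oate
Conditions: BF3·OEt2, CH2Cl2, −78 → −40 °C; aq. NaHCO3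
Reagents that add atoms: none
Why: Intramolecular Hosomi–Sakurai reaction in which C7 of the allylsilane attacks the BF3-activated aldehyde (SE2′, loss of Me3Si) through a chair-like six-membered transition state fused trans to ring A, with the C6–O bond and the C7 side chain both equatorial; this should set 6α-OH and 7α-H and unveils the C11(13) acrylate.

Step 21
Reactants: 35 methyl 2-(hydroxymethyl)acrylate
Product: 36 methyl 2-[(tert-butyldimethylsilyloxy)methyl]acrylate
Conditions: TBSCl, imidazole, CH2Cl2, 0 °C → rt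
Reagents that add atoms: tert-butyldimethylsilyl chloride, CC(C)(C)[Si](C)(C)Cl
Why: Standard silylation of a primary allylic alcohol.

Step 22
Reactants: 36 methyl 2-[(tert-butyldimethylsilyloxy)methyl]acrylate
Product: 37 2-[(tert-butyldimethylsilyloxy)methyl]acrylic acid
Conditions: LiOH·H2O, THF–H2O, 0 °C; then 1 M HCl to pH 4
Reagents that add atoms: lithium hydroxide, [Li+].[OH-]
Why: Saponification of the methyl ester at 0 °C, under which a primary TBS ether survives, gives the acid for the acylation.

Step 23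
Reactants: 34 6α-hydroxy ester; 37 2-[(tert-butyldimethylsilyloxy)methyl]acrylic acid
Product: 39 tris-TBS ether of the target, via mixed anhydride 38 (not isolated)
Conditions: 2,4,6-trichlorobenzoyl chloride, Et3N, THF, rt; then 34, DMAP, toluene, rt → 40 °C
Reagents that add atoms: none
Why: Yamaguchi esterification through the mixed anhydride acylates the hindered equatorial 6α-hydroxyl with retention at C6, the DMAP-activated acyl transfer being expected to outpace lactonisation onto the C12 ester.

Step 24
Reactants: 39 tris-TBS ether of the target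
Product: 40 methyl (1R,3S,5S,6S,7S,10R)-1β,3β-dihydroxy-6α-{[2-(hydroxymethyl)acryloyl]oxy}eudesma-4(15),11(13)-dien-12-oate (CNP0247525.1)
Conditions: HF·pyridine, pyridine, THF, 0 °C → rt
Reagents that add atoms: none
Why: Buffered HF·pyridine cleaves the three silyl ethers under conditions that leave both acrylate esters and the allylic alcohol untouched, releasing the target.

**Compound list**

1 | (R)-carvone | O=C1C[C@H](C(C)=C)CC=C1C | starting material
2 | (5R)-5-(1-hydroperoxy-1-methoxyethyl)-2-methylcyclohex-2-en-1-one (epimers at the peroxy carbon) | O=C1C[C@H](C(C)(OC)OO)CC=C1C | intermediate (not isolated)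
3 | (5R)-5-[1-(acetylperoxy)-1-methoxyethyl]-2-methylcyclohex-2-en-1-one | O=C1C[C@H](C(C)(OC)OOC(C)=O)CC=C1C | intermediate (not isolated)
4 | (R)-5-acetoxy-2-methylcyclohex-2-en-1-one | O=C1C[C@H](OC(C)=O)CC=C1C | intermediate
5 | (R)-5-hydroxy-2-methylcyclohex-2-en-1-one | O=C1C[C@H](O)CC=C1C | intermediate
6 | (bromomethyl)chlorodimethylsilane | C[Si](C)(Cl)CBr | starting material
7 | (R)-5-{[(bromomethyl)dimethylsilyl]oxy}-2-methylcyclohex-2-en-1-one | O=C1C[C@H](O[Si](C)(C)CBr)CC=C1C | intermediate
8 | allyltributylstannane | C=CC[Sn](CCCC)(CCCC)CCCC | starting material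
9 | silylmethyl radical derived from 7 (CH2• on silicon) | O=C1C[C@H](O[Si](C)(C)[CH2])CC=C1C | intermediate (not isolated)
10 | bridged siloxane α-keto radical at C10 (C5–C6 bond formed) | C[Si]1(C)C[C@H]2C[C@@H](O1)CC(=O)[C]2C | intermediate (not isolated)
11 | (1R,5S,6R)-6-allyl-3,3,6-trimethyl-2-oxa-3-silabicyclo[3.3.1]nonan-7-one (siloxane bridging O3 and C6 on the β face; C1 ketone; C10 β-methyl, α-allyl) | C[Si]1(C)C[C@H]2C[C@@H](O1)CC(=O)[C@]2(C)CC=C | intermediate
12 | (1R,5S,6R,7R)-6-allyl-3,3,6-trimethyl-2-oxa-3-silabicyclo[3.3.1]nonan-7-ol (1β-OH, cis to the bridge) | C[Si]1(C)C[C@H]2C[C@@H](O1)C[C@@H](O)[C@]2(C)CC=C | intermediate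
13 | 1β-TBS ether of 12 | C[Si]1(C)C[C@H]2C[C@@H](O1)C[C@@H](O[Si](C)(C)C(C)(C)C)[C@]2(C)CC=C | intermediate
14 | ring-A diol: 1β-OTBS, 3β-OH, 5β-CH2OH (C6), 10β-methyl, 10α-allyl cyclohexane (5α-H) | OC[C@H]1C[C@@H](O)C[C@@H](O[Si](C)(C)C(C)(C)C)[C@]1(C)CC=C | intermediate
15 | 6-O-triethylsilyl ether of 14 (3β-OH free) | CC[Si](CC)(CC)OC[C@H]1C[C@@H](O)C[C@@H](O[Si](C)(C)C(C)(C)C)[C@]1(C)CC=C | intermediate
16 | C3 ketone: 1β-OTBS, 6-OTES, 10β-methyl, 10α-allyl cyclohexan-3-one | CC[Si](CC)(CC)OC[C@H]1CC(=O)C[C@@H](O[Si](C)(C)C(C)(C)C)[C@]1(C)CC=C | intermediate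
17 | lithium C3=C4 enolate of 16 | CC[Si](CC)(CC)OC[C@H]1C=C([O-])C[C@@H](O[Si](C)(C)C(C)(C)C)[C@]1(C)CC=C.[Li+] | intermediate (not isolated)
18 | 4α-(dimethylaminomethyl) derivative of 16 (Mannich base; 4β-epimer equally serviceable) | CC[Si](CC)(CC)OC[C@H]1[C@H](CN(C)C)C(=O)C[C@@H](O[Si](C)(C)C(C)(C)C)[C@]1(C)CC=C | intermediate
19 | trimethylammonium iodide of 18 | CC[Si](CC)(CC)OC[C@H]1[C@H](C[N+](C)(C)C)C(=O)C[C@@H](O[Si](C)(C)C(C)(C)C)[C@]1(C)CC=C.[I-] | intermediate (not isolated)
20 | 4(15)-methylene C3 ketone (1β-OTBS, 6-OTES, 10α-allyl) | CC[Si](CC)(CC)OC[C@H]1C(=C)C(=O)C[C@@H](O[Si](C)(C)C(C)(C)C)[C@]1(C)CC=C | intermediate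
21 | 3β-allylic alcohol (1β-OTBS, 6-OTES, 4(15)-ene, 10α-allyl) | CC[Si](CC)(CC)OC[C@H]1C(=C)[C@@H](O)C[C@@H](O[Si](C)(C)C(C)(C)C)[C@]1(C)CC=C | intermediate
22 | 1β,3β-bis-TBS ether (6-OTES, 4(15)-ene, 10α-allyl) | CC[Si](CC)(CC)OC[C@H]1C(=C)[C@@H](O[Si](C)(C)C(C)(C)C)C[C@@H](O[Si](C)(C)C(C)(C)C)[C@]1(C)CC=C | intermediate
23 | C7 disiamylborane adduct of 22 | CC[Si](CC)(CC)OC[C@H]1C(=C)[C@@H](O[Si](C)(C)C(C)(C)C)C[C@@H](O[Si](C)(C)C(C)(C)C)[C@]1(C)CCCB(C(C)C(C)C)C(C)C(C)C | intermediate (not isolated)
24 | C7 primary alcohol (C10 chain = 3-hydroxypropyl) | CC[Si](CC)(CC)OC[C@H]1C(=C)[C@@H](O[Si](C)(C)C(C)(C)C)C[C@@H](O[Si](C)(C)C(C)(C)C)[C@]1(C)CCCO | intermediate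
25 | C7 aldehyde (C10 chain = 3-oxopropyl) | CC[Si](CC)(CC)OC[C@H]1C(=C)[C@@H](O[Si](C)(C)C(C)(C)C)C[C@@H](O[Si](C)(C)C(C)(C)C)[C@]1(C)CCC=O | intermediate
26 | trimethyl phosphonoacetate | COC(=O)CP(=O)(OC)OC | starting material
27 | (iodomethyl)trimethylsilane | C[Si](C)(C)CI | starting material
28 | sodium salt of 26 | COC(=O)[CH-]P(=O)(OC)OC.[Na+] | intermediate (not isolated)
29 | methyl 2-(dimethoxyphosphoryl)-3-(trimethylsilyl)propanoate (racemic) | COC(=O)C(C[Si](C)(C)C)P(=O)(OC)OC | intermediate
30 | sodium salt of 29 | COC(=O)[C-](C[Si](C)(C)C)P(=O)(OC)OC.[Na+] | intermediate (not isolated)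
31 | allylsilane ester: C10 chain = CH2CH2CH=C(CH2SiMe3)CO2Me (E/Z), 6-OTES | CC[Si](CC)(CC)OC[C@H]1C(=C)[C@@H](O[Si](C)(C)C(C)(C)C)C[C@@H](O[Si](C)(C)C(C)(C)C)[C@]1(C)CCC=C(C[Si](C)(C)C)C(=O)OC | intermediate
32 | C6 primary alcohol of 31 | OC[C@H]1C(=C)[C@@H](O[Si](C)(C)C(C)(C)C)C[C@@H](O[Si](C)(C)C(C)(C)C)[C@]1(C)CCC=C(C[Si](C)(C)C)C(=O)OC | intermediate
33 | C6 aldehyde (5α-H, formyl group equatorial) | O=C[C@H]1C(=C)[C@@H](O[Si](C)(C)C(C)(C)C)C[C@@H](O[Si](C)(C)C(C)(C)C)[C@]1(C)CCC=C(C[Si](C)(C)C)C(=O)OC | intermediate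
34 | methyl 1β,3β-bis(tert-butyldimethylsilyloxy)-6α-hydroxyeudesma-4(15),11(13)-dien-12-oate (5α-H, 7α-H) | O[C@@H]1[C@H]2C(=C)[C@@H](O[Si](C)(C)C(C)(C)C)C[C@@H](O[Si](C)(C)C(C)(C)C)[C@]2(C)CC[C@H]1C(=C)C(=O)OC | intermediate
35 | methyl 2-(hydroxymethyl)acrylate | C=C(CO)C(=O)OC | starting material
36 | methyl 2-[(tert-butyldimethylsilyloxy)methyl]acrylate | C=C(CO[Si](C)(C)C(C)(C)C)C(=O)OC | intermediate
37 | 2-[(tert-butyldimethylsilyloxy)methyl]acrylic acid | C=C(CO[Si](C)(C)C(C)(C)C)C(=O)O | intermediate
38 | mixed anhydride of 37 and 2,4,6-trichlorobenzoic acid | C=C(CO[Si](C)(C)C(C)(C)C)C(=O)OC(=O)c1c(Cl)cc(Cl)cc1Cl | intermediate (not isolated)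
39 | methyl 1β,3β-bis(tert-butyldimethylsilyloxy)-6α-({2-[(tert-butyldimethylsilyloxy)methyl]acryloyl}oxy)eudesma-4(15),11(13)-dien-12-oate | C=C(CO[Si](C)(C)C(C)(C)C)C(=O)O[C@@H]1[C@H]2C(=C)[C@@H](O[Si](C)(C)C(C)(C)C)C[C@@H](O[Si](C)(C)C(C)(C)C)[C@]2(C)CC[C@H]1C(=C)C(=O)OC | intermediate
40 | methyl (1R,3S,5S,6S,7S,10R)-1β,3β-dihydroxy-6α-{[2-(hydroxymethyl)acryloyl]oxy}eudesma-4(15),11(13)-dien-12-oate | C=C(CO)C(=O)O[C@@H]1[C@H]2C(=C)[C@@H](O)C[C@@H](O)[C@]2(C)CC[C@H]1C(=C)C(=O)OC | target

**Step count**

Total: 24 steps. Longest linear sequence: 21 steps (steps 1–15, 17–20, 23, 24). Steps 16, 21 and 22 are side branches.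

**Steps most likely to fail**

1. Step 4 (proposed new method). Allyl transfer to the silylmethyl radical may occur before ring closure, or capture of the hindered tertiary C10 radical may be too slow to sustain the chain. The fallback uses known reactions only, sets out from 7 and returns at 11; it separates the two radical events. Slow addition of Bu3SnH with AIBN to 7 in benzene at 80 °C (reductive silicon-tethered radical cyclisation) should give the C10–H bridged siloxane ketone F1. TMSCl, NaI and Et3N in MeCN under equilibrating conditions convert it into the more substituted C1=C10 trimethylsilyl enol ether F2, and NBS in THF at 0 °C gives the tertiary C10 bromo ketone F3. Keck allylation of F3 with 8 and AIBN regenerates the same C10 radical, now with no competing step, and should deliver 11 with the same anti selectivity.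

2. Step 5. Hydride may be delivered to the β face, since the α face is partly screened by the axial C9 arm, or the new alkoxide may attack silicon and scramble the siloxane. The fallback sets out from 11 and returns at 14; it reduces C1 only after the ring is unlocked. Tamao oxidation of 11 (H2O2, KHCO3) gives the 3β,6-dihydroxy C1 ketone F4. NaBH4 in MeOH should then add axially, anti to the axial C14 methyl as in Wieland–Miescher-type ketones, to give the 1β,3β,6-triol F5. TESCl (2.1 equiv) with imidazole silylates the primary and the unhindered C3 hydroxyl and leaves the neopentyl C1 hydroxyl, giving the 3,6-bis-TES ether F6. TBSOTf with 2,6-lutidine gives the 1-O-TBS 3,6-bis-TES ether F7, and PPTS in MeOH removes both TES groups to return 14.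

3. Step 20. The closure may show poor diastereocontrol, the C4(15) alkene may migrate into conjugation with the aldehyde under acid, or protodesilylation or lactonisation may intervene. The fallback sets out from 25 and returns at 39; ring B is closed by a carbonyl-ene reaction and C12 is oxidised afterwards. Wittig reaction of 25 with Ph3P=CMe2 gives the homoprenyl compound F8; PPTS in MeOH gives the C6 alcohol F9 and Dess–Martin oxidation the C6 aldehyde F10. Me2AlCl in CH2Cl2 at −78 °C should close ring B in the type I carbonyl-ene mode (citronellal to isopulegol) through the all-equatorial chair to give the 6α-hydroxy-7β-isopropenyl decalin F11. Yamaguchi acylation with 37 gives the 6-O-acyl isopropenyl compound F12. SeO2 in dioxane at 80 °C oxidises the isopropenyl methyl to the C12 enal F13; the weak point is competition from the C4(15) alkene, whose allylic positions are both methines. Pinnick oxidation gives the C12 acid F14, and TMSCHN2 returns 39.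

**Further compounds**

F1 | step 4 | 3,3,6-trimethyl-2-oxa-3-silabicyclo[3.3.1]nonan-7-one (C10–H, either epimer) | C[Si]1(C)C[C@H]2C[C@@H](O1)CC(=O)C2C
F2 | step 4 | C1=C10 trimethylsilyl enol ether of F1 | C[Si]1(C)C[C@H]2C[C@@H](O1)CC(O[Si](C)(C)C)=C2C
F3 | step 4 | C10 bromo ketone (6-bromo-3,3,6-trimethyl-2-oxa-3-silabicyclo[3.3.1]nonan-7-one, either epimer) | C[Si]1(C)C[C@H]2C[C@@H](O1)CC(=O)C2(C)Br
F4 | step 5 | 3β-hydroxy-5β-(hydroxymethyl)-10β-methyl-10α-allyl cyclohexan-1-one | OC[C@H]1C[C@@H](O)CC(=O)[C@]1(C)CC=C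
F5 | step 5 | 1β,3β,6-triol | OC[C@H]1C[C@@H](O)C[C@@H](O)[C@]1(C)CC=C
F6 | step 5 | 3,6-bis-O-triethylsilyl ether of F5 (1β-OH free) | CC[Si](CC)(CC)OC[C@H]1C[C@@H](O[Si](CC)(CC)CC)C[C@@H](O)[C@]1(C)CC=C
F7 | step 5 | 1-O-TBS 3,6-bis-O-TES ether | CC[Si](CC)(CC)OC[C@H]1C[C@@H](O[Si](CC)(CC)CC)C[C@@H](O[Si](C)(C)C(C)(C)C)[C@]1(C)CC=C
F8 | step 20 | homoprenyl compound (C10 chain = CH2CH2CH=CMe2; 6-OTES, 1β,3β-bis-OTBS, 4(15)-ene) | CC[Si](CC)(CC)OC[C@H]1C(=C)[C@@H](O[Si](C)(C)C(C)(C)C)C[C@@H](O[Si](C)(C)C(C)(C)C)[C@]1(C)CCC=C(C)C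
F9 | step 20 | C6 alcohol of F8 | OC[C@H]1C(=C)[C@@H](O[Si](C)(C)C(C)(C)C)C[C@@H](O[Si](C)(C)C(C)(C)C)[C@]1(C)CCC=C(C)C
F10 | step 20 | C6 aldehyde of F8 | O=C[C@H]1C(=C)[C@@H](O[Si](C)(C)C(C)(C)C)C[C@@H](O[Si](C)(C)C(C)(C)C)[C@]1(C)CCC=C(C)C
F11 | step 20 | 1β,3β-bis(TBS-oxy)eudesma-4(15),11-dien-6α-ol | O[C@@H]1[C@H]2C(=C)[C@@H](O[Si](C)(C)C(C)(C)C)C[C@@H](O[Si](C)(C)C(C)(C)C)[C@]2(C)CC[C@H]1C(C)=C
F12 | step 20 | 6α-O-{2-[(TBS-oxy)methyl]acryloyl} ester of F11 | C=C(CO[Si](C)(C)C(C)(C)C)C(=O)O[C@@H]1[C@H]2C(=C)[C@@H](O[Si](C)(C)C(C)(C)C)C[C@@H](O[Si](C)(C)C(C)(C)C)[C@]2(C)CC[C@H]1C(C)=C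
F13 | step 20 | C12 enal (eudesma-4(15),11(13)-dien-12-al) of F12 | C=C(CO[Si](C)(C)C(C)(C)C)C(=O)O[C@@H]1[C@H]2C(=C)[C@@H](O[Si](C)(C)C(C)(C)C)C[C@@H](O[Si](C)(C)C(C)(C)C)[C@]2(C)CC[C@H]1C(=C)C=O
F14 | step 20 | C12 acid (free acid of 39) | C=C(CO[Si](C)(C)C(C)(C)C)C(=O)O[C@@H]1[C@H]2C(=C)[C@@H](O[Si](C)(C)C(C)(C)C)C[C@@H](O[Si](C)(C)C(C)(C)C)[C@]2(C)CC[C@H]1C(=C)C(=O)O
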